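**Retrosynthetic overview**
- Last bond: C8–prenyl, made by alkylative dearomatization of the fully substituted phenol acid with prenyl bromide; the quaternary centre is set by the side-chain centre through a lithium carboxylate–phenoxide aggregate.
- The acid comes from the enal. The enal chain is the carvone skeleton opened between C1 and C6 (C1 becomes CHO then CO2H, C6 becomes ArCH2), so the only purchased stereocentre is C5 of (R)-carvone.
- Key disconnection: aryl C8–CH2, made by a light-driven ring-opening C–H alkylation of the chromene phenol with the N-carveyloxyphthalimide (from carvone by Luche reduction and Mitsunobu reaction).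
- Core: 2,4,6-trihydroxybenzophenone plus prenal (Knoevenagel condensation, oxa-6π closure) gives the chromene.
- Ring order: benzene ring bought; pyran ring closed first; carvone ring opened in the key step; benzene ring dearomatized last to the cyclohexadienone.

Labels used below: chromene numbering for the core (O1, C2 … C8a); carvone numbering for the terpene unit (C1 carbonyl or carbinol carbon, C5 the isopropenyl-bearing stereocentre, C6 the CH2 between them). The target has (R) at the side-chain centre and (S) at the quaternary carbon C8.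

Step 1
Reactants: 1 2,4,6-trihydroxybenzophenone; 2 3-methylbut-2-enal (prenal)
Product: 4 (5,7-dihydroxy-2,2-dimethyl-2H-chromen-6-yl)(phenyl)methanone, via 1-oxatriene 3 (not isolated)
Conditions: 2 (1.05 equiv), ethylenediammonium diacetate (10 mol %), toluene, 100 °C
Reagents that add atoms: none
Why: Knoevenagel condensation at a ring CH between two hydroxyls gives the 1-oxatriene (ortho-quinone methide) 3, whose oxa-6π electrocyclization should close onto the oxygen para to the benzoyl group because the ortho oxygens stay in the hydrogen bond to the benzoyl carbonyl; the 8-benzoyl regioisomer and any bis-chromene are removed on silica.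

Step 2
Reactants: 5 (R)-(−)-carvone
Product: 6 (1R,5R)-2-methyl-5-(prop-1-en-2-yl)cyclohex-2-en-1-ol (cis-carveol)
Conditions: NaBH4 (1.0 equiv), CeCl3·7H2O (1.0 equiv), MeOH, −20 °C
Reagents that add atoms: none
Why: Luche 1,2-reduction, in which axial hydride attack on the half-chair with equatorial isopropenyl gives the equatorial alcohol cis to the isopropenyl group (1R, high dr) and leaves the (R) centre at C5 untouched.

Step 3
Reactants: 6 (1R,5R)-cis-carveol; 7 N-hydroxyphthalimide
Product: 8 2-{[(1S,5R)-2-methyl-5-(prop-1-en-2-yl)cyclohex-2-en-1-yl]oxy}isoindoline-1,3-dione (trans)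
Conditions: PPh3 (1.3 equiv), diisopropyl azodicarboxylate (1.3 equiv), THF, 0 → 23 °C
Reagents that add atoms: none
Why: Mitsunobu reaction, in which the acidic N–OH (pKa about 6) displaces the phosphonium-activated allylic alcohol with inversion to give the trans (1S) ether, the isomer whose later alkoxy radical cannot reach the isopropenyl group; C5 is untouched.

Step 4
Reactants: 4 (5,7-dihydroxy-2,2-dimethyl-2H-chromen-6-yl)(phenyl)methanone; 8 trans-N-carveyloxyphthalimide
Product: 10 (2E,5R)-5-[(6-benzoyl-5,7-dihydroxy-2,2-dimethyl-2H-chromen-8-yl)methyl]-2,6-dimethylhepta-2,6-dienal, via Z-enal 9 (not isolated)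
Conditions: 4 (1.5 equiv), 8 (1.0 equiv), Cs2CO3 (0.5 equiv), MeCN (0.05 M, degassed), 405 nm LEDs, 20 °C; then PhSH (10 mol %), dark, 23 °C; aq. NH4Cl
Reagents that add atoms: none
Why: Proposed new method: the caesium phenoxide of 4 and the phthalimide acceptor 8 should form an electron donor–acceptor pair whose charge-transfer excitation (no long-lived phenoxide excited state is needed, so the fast proton-transfer decay of ortho-acylphenols does not matter) gives the phenoxyl radical, phthalimide anion and the carveyloxy radical; β-scission of C1–C6, driven by formation of the conjugated enal, releases a primary radical at C6 next to the intact (R) centre, and this radical is captured at C8, the only unsubstituted ring carbon, before the slow 1,2-vinyl shift of a homoallyl radical (about 10^4 s−1) can erode the stereocentre; tautomerization restores the phenol, the phthalimide anion passes the base on, and thiolate addition–elimination then equilibrates the Z-enal 9 (the cis ring geometry of carvone) to the E-enal 10, with no new stereocentre formed; the closest known reactions are the donor–acceptor-complex generation of alkoxy radicals from N-alkoxyphthalimides with Hantzsch ester followed by β-scission, and the light-driven ortho-alkylation of phenoxides with alkyl iodides, but a phenoxide serving as both donor and radical acceptor in a ring-opening C–H alkylation has not been reported.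

Step 5
Reactants: 10 (2E,5R)-enal
Product: 11 (2E,5R)-5-[(6-benzoyl-5,7-dihydroxy-2,2-dimethyl-2H-chromen-8-yl)methyl]-2,6-dimethylhepta-2,6-dienoic acid
Conditions: NaClO2 (3 equiv), NaH2PO4 (4 equiv), 2-methyl-2-butene (40 equiv), t-BuOH/THF/H2O (4:2:1), 0 °C
Reagents that add atoms: sodium chlorite, [Na+].[O-]Cl=O
Why: Pinnick oxidation, in which chlorous acid oxidizes only the aldehyde and keeps the E-alkene and the remote stereocentre, while the large excess of 2-methyl-2-butene removes HOCl before it can chlorinate the phenol ring or the chromene and isopropenyl alkenes.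

Step 6
Reactants: 11 (2E,5R)-acid; 12 1-bromo-3-methylbut-2-ene (prenyl bromide)
Product: 13 (2E,5R)-5-{[(8S)-6-benzoyl-7-hydroxy-2,2-dimethyl-8-(3-methylbut-2-en-1-yl)-5-oxo-5,8-dihydro-2H-chromen-8-yl]methyl}-2,6-dimethylhepta-2,6-dienoic acid
Conditions: LiN(SiMe3)2 (3.3 equiv), THF/toluene (1:3), −40 °C; 12 (1.2 equiv), −40 → 0 °C; aq. citric acid
Reagents that add atoms: none
Why: Alkylative dearomatization (SN2 C-alkylation of a lithium phenoxide, as in lupulone-type gem-dialkyl acylphloroglucinols) at C8, with tight lithium ion pairing suppressing O-alkylation and alkylation at C4a disfavoured because it would break the chromene conjugation; the C8 stereocentre is intended to be set by the (R) centre two bonds away, because the side-chain lithium carboxylate should join the lithium aggregate at O7 and hold the enoate arm over the O7 edge with isopropenyl pointing away and C5–H over the pyran oxygen, so that C5 sits on one face and prenyl bromide enters from the other, which by this model gives (8S).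

**Compound list**
1 | 2,4,6-trihydroxybenzophenone | O=C(c1ccccc1)c1c(O)cc(O)cc1O | starting material
2 | 3-methylbut-2-enal (prenal) | CC(C)=CC=O | starting material
3 | 4-benzoyl-3,5-dihydroxy-6-(3-methylbut-2-en-1-ylidene)cyclohexa-2,4-dien-1-one (1-oxatriene) | O=C1C=C(O)C(C(=O)c2ccccc2)=C(O)C1=CC=C(C)C | intermediate
4 | (5,7-dihydroxy-2,2-dimethyl-2H-chromen-6-yl)(phenyl)methanone | CC1(C)C=Cc2c(O)c(C(=O)c3ccccc3)c(O)cc2O1 | intermediate
5 | (R)-(−)-carvone | CC1=CC[C@H](CC1=O)C(C)=C | starting material
6 | (1R,5R)-2-methyl-5-(prop-1-en-2-yl)cyclohex-2-en-1-ol (cis-carveol) | CC1=CC[C@H](C[C@H]1O)C(C)=C | intermediate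
7 | N-hydroxyphthalimide | O=C1c2ccccc2C(=O)N1O | starting material
8 | 2-{[(1S,5R)-2-methyl-5-(prop-1-en-2-yl)cyclohex-2-en-1-yl]oxy}isoindoline-1,3-dione | CC1=CC[C@H](C[C@@H]1ON1C(=O)c2ccccc2C1=O)C(C)=C | intermediate
9 | (2Z,5R)-5-[(6-benzoyl-5,7-dihydroxy-2,2-dimethyl-2H-chromen-8-yl)methyl]-2,6-dimethylhepta-2,6-dienal | C=C(C)[C@H](C/C=C(/C)C=O)Cc1c(O)c(C(=O)c2ccccc2)c(O)c2C=CC(C)(C)Oc12 | intermediate
10 | (2E,5R)-5-[(6-benzoyl-5,7-dihydroxy-2,2-dimethyl-2H-chromen-8-yl)methyl]-2,6-dimethylhepta-2,6-dienal | C=C(C)[C@H](C/C=C(\C)C=O)Cc1c(O)c(C(=O)c2ccccc2)c(O)c2C=CC(C)(C)Oc12 | intermediate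
11 | (2E,5R)-5-[(6-benzoyl-5,7-dihydroxy-2,2-dimethyl-2H-chromen-8-yl)methyl]-2,6-dimethylhepta-2,6-dienoic acid | C=C(C)[C@H](C/C=C(\C)C(=O)O)Cc1c(O)c(C(=O)c2ccccc2)c(O)c2C=CC(C)(C)Oc12 | intermediate
12 | 1-bromo-3-methylbut-2-ene (prenyl bromide) | CC(C)=CCBr | starting material
13 | (2E,5R)-5-{[(8S)-6-benzoyl-7-hydroxy-2,2-dimethyl-8-(3-methylbut-2-en-1-yl)-5-oxo-5,8-dihydro-2H-chromen-8-yl]methyl}-2,6-dimethylhepta-2,6-dienoic acid | C=C(C)[C@H](C/C=C(\C)C(=O)O)C[C@@]1(CC=C(C)C)C(O)=C(C(=O)c2ccccc2)C(=O)C2=C1OC(C)(C)C=C2 | target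

**Step count and risks**
Total steps: 6. Longest linear sequence: 5 steps (5 → 6 → 8 → 10 → 11 → 13).

The three steps most likely to fail are steps 4, 6 and 5.

Step 4 (the proposed new reaction) may fail through back electron transfer, reduction of the alkoxy radical, or radical attack at oxygen or at the chromene alkene. The fallback uses known chemistry and sets out from 4 and 8. Compound 4 is brominated at C8 with N-bromosuccinimide (CH2Cl2, −78 °C) to (8-bromo-5,7-dihydroxy-2,2-dimethyl-2H-chromen-6-yl)(phenyl)methanone F1. Both phenols are acetylated (Ac2O, pyridine) to 6-benzoyl-8-bromo-2,2-dimethyl-2H-chromene-5,7-diyl diacetate F2. F2 is then joined to 8 by the established nickel/photoredox cross-coupling of aryl bromides with N-alkoxyphthalimides that runs through alkoxy-radical β-scission (NiBr2(dme), 4,4′-di-tert-butyl-2,2′-bipyridine, Hantzsch ester, 2,4,5,6-tetra(9H-carbazol-9-yl)isophthalonitrile, 2,6-lutidine, blue LEDs). This gives (2Z,5R)-5-[(5,7-diacetoxy-6-benzoyl-2,2-dimethyl-2H-chromen-8-yl)methyl]-2,6-dimethylhepta-2,6-dienal F3. K2CO3 in MeOH removes both acetates and catalytic PhSH sets the E-enal, which brings the route back at 10.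

Step 6 may give O-prenylation, alkylation at C4a, or a poor ratio of C8 epimers if the lithium aggregate does not hold the carboxylate arm as assumed. The fallback sets out from 11 and replaces the kinetic lithium alkylation by a Tsuji–Trost prenylation: Pd(PPh3)4 (zerovalent palladium, 5 mol %) and tert-butyl (3-methylbut-2-en-1-yl) carbonate in THF at 23 °C. Under these conditions O-prenyl ethers and the prenyl ester ionize again and are funnelled to the C8-prenyl compounds. Compound 13 is then separated by preparative reverse-phase HPLC from its C8 epimer, (2E,5R)-5-{[(8R)-6-benzoyl-7-hydroxy-2,2-dimethyl-8-(3-methylbut-2-en-1-yl)-5-oxo-5,8-dihydro-2H-chromen-8-yl]methyl}-2,6-dimethylhepta-2,6-dienoic acid F5. This fallback comes back to the route at 13.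

Step 5 may chlorinate or oxidize the electron-rich phenol ring. The fallback sets out from 10 and reverses the order of the last two operations. LiN(SiMe3)2 (2.1 equiv) and 12 in THF/toluene convert 10 into the dearomatized enal (2E,5R)-5-{[(8S)-6-benzoyl-7-hydroxy-2,2-dimethyl-8-(3-methylbut-2-en-1-yl)-5-oxo-5,8-dihydro-2H-chromen-8-yl]methyl}-2,6-dimethylhepta-2,6-dienal F4, with C8 epimers separated on silica. The chlorite oxidation is then run on F4, whose ring is a vinylogous acid and no longer a phenol. This joins the route at 13.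

**Further compounds**
F1 | step 4 | (8-bromo-5,7-dihydroxy-2,2-dimethyl-2H-chromen-6-yl)(phenyl)methanone | CC1(C)C=Cc2c(O)c(C(=O)c3ccccc3)c(O)c(Br)c2O1
F2 | step 4 | 6-benzoyl-8-bromo-2,2-dimethyl-2H-chromene-5,7-diyl diacetate | CC(=O)Oc1c(C(=O)c2ccccc2)c(OC(C)=O)c(Br)c2OC(C)(C)C=Cc12
F3 | step 4 | (2Z,5R)-5-[(5,7-diacetoxy-6-benzoyl-2,2-dimethyl-2H-chromen-8-yl)methyl]-2,6-dimethylhepta-2,6-dienal | C=C(C)[C@H](C/C=C(/C)C=O)Cc1c(OC(C)=O)c(C(=O)c2ccccc2)c(OC(C)=O)c2C=CC(C)(C)Oc12
F4 | step 5 | (2E,5R)-5-{[(8S)-6-benzoyl-7-hydroxy-2,2-dimethyl-8-(3-methylbut-2-en-1-yl)-5-oxo-5,8-dihydro-2H-chromen-8-yl]methyl}-2,6-dimethylhepta-2,6-dienal | C=C(C)[C@H](C/C=C(\C)C=O)C[C@@]1(CC=C(C)C)C(O)=C(C(=O)c2ccccc2)C(=O)C2=C1OC(C)(C)C=C2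
F5 | step 6 | (2E,5R)-5-{[(8R)-6-benzoyl-7-hydroxy-2,2-dimethyl-8-(3-methylbut-2-en-1-yl)-5-oxo-5,8-dihydro-2H-chromen-8-yl]methyl}-2,6-dimethylhepta-2,6-dienoic acid | C=C(C)[C@H](C/C=C(\C)C(=O)O)C[C@]1(CC=C(C)C)C(O)=C(C(=O)c2ccccc2)C(=O)C2=C1OC(C)(C)C=C2
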